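**Retrosynthetic overview**

Locants used here: C1 = quaternary epoxide carbon bearing CH2OBz, C2 = epoxide CH, C3=C4 = ring alkene, C5 = CHOBz, C6 = CHOH (target: C1 S, C2 R, C5 R, C6 S).
Endgame: the oxirane is closed last by hydroxyl-directed epoxidation of diene 13, which comes from the bridged keto benzoate 8 by one-carbon homologation at C1 and loss of the doubly allylic C2 oxygen.
Key disconnection: the C2–C3 and C5–C6 bonds are made together in a [3+3] annulation in which zerovalent palladium lets the enamine of 2,2-dimethyl-1,3-dioxan-5-one (C2–C1–C6) attack both ends of acrolein diacetate (C3–C4–C5) in sequence.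
Enabling feature: C2 and C6 flank C1 and both carry oxygen on the same ring face, so C2–C1–C6 is a dioxanone whose acetonide ring (absent from the target) forces the two new bonds cis and makes the carbocycle a bridge; because the C5 oxygen sits on an allylic carbon of C3=C4–C5, the bridged alkene 7, although chiral, gives a mirror-symmetric allyl radical, so the benzoate and the absolute configuration can be set together under catalyst control.
Ring order: carbocycle first, as a 2,4-dioxabicyclo[3.3.1]nonene (step 2); the temporary dioxane ring is opened in step 5; the oxirane is formed in step 8.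

Key step: step 2

Assumption: the sense of induction of the copper–bis(oxazoline) catalyst in step 3 is taken from simple cycloalkenes; should the antipode of 8 predominate, the enantiomeric ligand is used with no other change.

**Route**

Step 1
Reactants: 1 2,2-dimethyl-1,3-dioxan-5-one; 2 pyrrolidine
Product: 3 1-(2,2-dimethyl-4H-1,3-dioxin-5-yl)pyrrolidine
Conditions: 4 Å molecular sieves, toluene, rt
Reagents that add atoms: none
Why: Condensation of the secondary amine with the symmetrical ketone under removal of water (Stork enamine formation) can give only this enamine; no stereocenter is formed.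

Step 2
Reactants: 3 1-(2,2-dimethyl-4H-1,3-dioxin-5-yl)pyrrolidine; 4 prop-2-ene-1,1-diyl diacetate (acrolein diacetate)
Product: 7 rac-3,3-dimethyl-2,4-dioxabicyclo[3.3.1]non-6-en-9-one, via allylated enamine 5 (not isolated), via bicyclic iminium acetate 6 (not isolated)
Conditions: Pd(PPh3)4 (5 mol %), i-Pr2NEt (2 equiv), THF (0.02 M, slow addition of 3 and 4), rt to 60 °C; then AcOH/NaOAc buffer, H2O, rt
Reagents that add atoms: water, O
Why: Proposed new method: zerovalent palladium ionises one acetate of 4 to a 1-acetoxyallyl complex, the enamine carbon attacks its oxygen-bearing terminus, the iminium relaxes to the less substituted enamine 5, a second ionisation of the new allylic acetate gives a 1-alkylallyl complex, and the enamine carbon closes onto its CH2 terminus to give 6, which the buffer hydrolyses to 7. The closest known reaction types are the Tsuji–Trost allylation of Stork enamines, the substitution of allylic geminal diacetates at the acetoxy-bearing carbon, the palladium-catalysed alpha,alpha'-annulation of enamines and beta-keto esters with 2-methylenepropane-1,3-diyl diacetate, and the Stork enamine annulation with acrolein; new is the use of a geminal diacetate as a three-carbon 1,3-dielectrophile, which leaves the C3=C4 alkene in the ring directly. Ring A (the carbocycle C1–C6) closes by 6-endo attack on the allyl terminus remote from the tether, through the anti allyl isomer reached by eta3–eta1–eta3 interconversion, the 4-exo alternative being far more strained; it can only form as a bridge across the dioxane, which gives the bicyclo[3.3.1] skeleton. The two bridgehead stereocenters are formed here with their relative configuration dictated by the bridge (both new bonds must be cis and axial on the dioxane), and no absolute control is sought because both enantiomers of 7 converge in step 3. The step needs attack at the acetoxy-bearing carbon first, ring closure faster than a second intermolecular allylation, and reaction through the less substituted enamine; the known regiochemistry of geminal diacetates, high dilution, and the preference of pyrrolidine enamines for the less substituted double bond with a pseudoaxial side chain should secure these. The product has no allylic leaving group and both neighbouring carbons are bridgeheads, so it can neither re-ionise nor eliminate to a diene.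

Step 3
Reactants: 7 rac-3,3-dimethyl-2,4-dioxabicyclo[3.3.1]non-6-en-9-one
Product: 8 (1S,5R,8R)-3,3-dimethyl-9-oxo-2,4-dioxabicyclo[3.3.1]non-6-en-8-yl benzoate
Conditions: Cu(MeCN)4PF6 (5 mol %), (S,S)-2,2'-isopropylidenebis(4-tert-butyl-2-oxazoline) (6 mol %), PhCO3t-Bu (1.5 equiv), MeCN, −20 °C
Reagents that add atoms: tert-butyl perbenzoate, CC(C)(C)OOC(=O)c1ccccc1
Why: In this copper-catalysed allylic benzoyloxylation (Kharasch–Sosnovsky reaction) hydrogen abstraction from the only allylic CH2 gives an allyl radical that is mirror-symmetric within the bicycle, so both enantiomers of 7 converge, and the chiral copper benzoate complex then delivers benzoate to one allyl terminus on the exo face (away from the ketal bridge), which sets C5 trans to the C6 oxygen and fixes the absolute configuration of the whole bicycle.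

Step 4
Reactants: 8 (1S,5R,8R)-3,3-dimethyl-9-oxo-2,4-dioxabicyclo[3.3.1]non-6-en-8-yl benzoate
Product: 9 (1R,5R,8R)-9-(methoxymethylidene)-3,3-dimethyl-2,4-dioxabicyclo[3.3.1]non-6-en-8-yl benzoate (E/Z mixture)
Conditions: Ph3P(CH2OMe)Cl, KN(SiMe3)2, THF, −78 to 0 °C
Reagents that add atoms: (methoxymethyl)triphenylphosphonium chloride, [Cl-].COC[P+](c1ccccc1)(c1ccccc1)c1ccccc1
Why: Wittig alkoxymethylenation of the bridging ketone, which cannot enolise because both alpha-carbons are bridgeheads, so neither epimerisation nor beta-elimination of the benzoate can compete; no stereocenter is formed.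

Step 5
Reactants: 9 (1R,5R,8R)-9-(methoxymethylidene)-3,3-dimethyl-2,4-dioxabicyclo[3.3.1]non-6-en-8-yl benzoate
Product: 11 (1R,6R)-5-formyl-6-hydroxycyclohexa-2,4-dien-1-yl benzoate, via dienal hemiketal 10 (not isolated)
Conditions: 0.5 M HCl, THF/H2O, 0 °C to rt
Reagents that add atoms: water, O
Why: Aqueous acid turns the enol ether into the formyl group and cleaves only the ketal C–O bond at C2, which is doubly allylic (between the enol ether and the ring alkene) whereas the one at C6 is singly allylic and next to the electron-withdrawing benzoate (acid-mediated beta-elimination of a beta-alkoxy aldehyde equivalent), giving the fully conjugated dienal as hemiketal 10, which loses acetone; C5 and C6 are untouched.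

Step 6
Reactants: 11 (1R,6R)-5-formyl-6-hydroxycyclohexa-2,4-dien-1-yl benzoate
Product: 12 (1R,6R)-6-hydroxy-5-(hydroxymethyl)cyclohexa-2,4-dien-1-yl benzoate
Conditions: NaBH4, CeCl3·7H2O, MeOH, −78 °C
Reagents that add atoms: none
Why: Luche reduction gives clean 1,2-reduction of the dienal at low temperature, where base-induced aromatisation should not compete; no stereocenter is formed.

Step 7
Reactants: 12 (1R,6R)-6-hydroxy-5-(hydroxymethyl)cyclohexa-2,4-dien-1-yl benzoate
Product: 13 [(5R,6R)-5-(benzoyloxy)-6-hydroxycyclohexa-1,3-dien-1-yl]methyl benzoate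
Conditions: BzCl (1.05 equiv), 2,4,6-collidine, CH2Cl2, −40 °C
Reagents that add atoms: benzoyl chloride, O=C(Cl)c1ccccc1
Why: Chemoselective esterification: the primary allylic hydroxyl is acylated much faster than the secondary one flanked by the benzoate and the substituted ring carbon; no stereocenter is touched.

Step 8
Reactants: 13 [(5R,6R)-5-(benzoyloxy)-6-hydroxycyclohexa-1,3-dien-1-yl]methyl benzoate
Product: 14 [(1R,4R,5S,6S)-4-(benzoyloxy)-5-hydroxy-7-oxabicyclo[4.1.0]hept-2-en-6-yl]methyl benzoate (target)
Conditions: VO(acac)2 (5 mol %), t-BuOOH, CH2Cl2, 0 °C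
Reagents that add atoms: tert-butyl hydroperoxide, CC(C)(C)OO
Why: Vanadium-catalysed hydroxyl-directed epoxidation delivers oxygen to the adjacent trisubstituted C1=C2 alkene on the face of the coordinating C6 hydroxyl, which sets both epoxide carbons cis to that hydroxyl and leaves the remote C3=C4 alkene untouched.

**Compound list**

1 | 2,2-dimethyl-1,3-dioxan-5-one | CC1(C)OCC(=O)CO1 | starting material
2 | pyrrolidine | C1CCNC1 | starting material
3 | 1-(2,2-dimethyl-4H-1,3-dioxin-5-yl)pyrrolidine | CC1(C)OCC(=CO1)N1CCCC1 | intermediate
4 | prop-2-ene-1,1-diyl diacetate (acrolein diacetate) | C=CC(OC(C)=O)OC(C)=O | starting material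
5 | 1-[2,2-dimethyl-5-(pyrrolidin-1-yl)-4H-1,3-dioxin-4-yl]prop-2-en-1-yl acetate (racemic, both diastereomers) | C=CC(OC(C)=O)C1OC(C)(C)OC=C1N1CCCC1 | intermediate
6 | rac-1-(3,3-dimethyl-2,4-dioxabicyclo[3.3.1]non-6-en-9-ylidene)pyrrolidin-1-ium acetate (racemate, one enantiomer drawn) | CC(=O)[O-].C1CC[N+](C1)=C1[C@H]2C=CC[C@@H]1OC(C)(C)O2 | intermediate
7 | rac-3,3-dimethyl-2,4-dioxabicyclo[3.3.1]non-6-en-9-one (racemate, the 1S,5R enantiomer drawn) | O=C1[C@H]2C=CC[C@@H]1OC(C)(C)O2 | intermediate
8 | (1S,5R,8R)-3,3-dimethyl-9-oxo-2,4-dioxabicyclo[3.3.1]non-6-en-8-yl benzoate (benzoate exo, trans to the neighbouring bridgehead oxygen) | O=C1[C@H]2C=C[C@@H](OC(=O)c3ccccc3)[C@@H]1OC(C)(C)O2 | intermediate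
9 | (1R,5R,8R)-9-(methoxymethylidene)-3,3-dimethyl-2,4-dioxabicyclo[3.3.1]non-6-en-8-yl benzoate (E/Z mixture) | COC=C1[C@H]2C=C[C@@H](OC(=O)c3ccccc3)[C@@H]1OC(C)(C)O2 | intermediate
10 | (1R,6R)-5-formyl-6-[(2-hydroxypropan-2-yl)oxy]cyclohexa-2,4-dien-1-yl benzoate | O=CC1=CC=C[C@@H](OC(=O)c2ccccc2)[C@@H]1OC(C)(C)O | intermediate
11 | (1R,6R)-5-formyl-6-hydroxycyclohexa-2,4-dien-1-yl benzoate | O=CC1=CC=C[C@@H](OC(=O)c2ccccc2)[C@@H]1O | intermediate
12 | (1R,6R)-6-hydroxy-5-(hydroxymethyl)cyclohexa-2,4-dien-1-yl benzoate | OCC1=CC=C[C@@H](OC(=O)c2ccccc2)[C@@H]1O | intermediate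
13 | [(5R,6R)-5-(benzoyloxy)-6-hydroxycyclohexa-1,3-dien-1-yl]methyl benzoate | O=C(OCC1=CC=C[C@@H](OC(=O)c2ccccc2)[C@@H]1O)c1ccccc1 | intermediate
14 | [(1R,4R,5S,6S)-4-(benzoyloxy)-5-hydroxy-7-oxabicyclo[4.1.0]hept-2-en-6-yl]methyl benzoate | O=C(OC[C@@]12O[C@@H]1C=C[C@@H](OC(=O)c1ccccc1)[C@@H]2O)c1ccccc1 | target

**Step count and risks**

Total step count: 8. Longest linear sequence: 8 steps (1 → 3 → 7 → 8 → 9 → 11 → 12 → 13 → 14).

Steps most likely to fail:

Step 2 (the proposed new method). The second allylic alkylation may lose to intermolecular allylation of another enamine. The first attack may go to the CH2 terminus and give a dead-end enol acetate. The 6-endo closure through the anti allyl isomer may be too slow. The fallback uses known chemistry, sets out from 3 and returns at 7. The Stork enamine annulation of 3 with acrolein (Michael addition followed by Mannich ring closure; dioxane, 0 °C to rt) should give the racemic amino ketone 3,3-dimethyl-6-(pyrrolidin-1-yl)-2,4-dioxabicyclo[3.3.1]nonan-9-one F1. Oxidation with mCPBA gives its N-oxide F2. Cope elimination (toluene, 80 °C) can only proceed away from the bridgehead and gives 7.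

Step 3. Hydrogen abstraction may be slow or unselective on this electron-poor, oxygen-rich alkene. Enantioselection between the two allyl termini may be insufficient. The yield based on the alkene may be low. The fallback sets out from 7 and returns at 8. Allylic hydroxylation with SeO2 (20 mol %) and t-BuOOH (ene reaction then [2,3]-shift on the exo face, with no symmetric intermediate) gives the racemic trans allylic alcohol (1S,5R,8R)-8-hydroxy-3,3-dimethyl-2,4-dioxabicyclo[3.3.1]non-6-en-9-one F3. Lipase-catalysed kinetic resolution (Candida antarctica lipase B, vinyl benzoate, toluene) then benzoylates one enantiomer to give 8. If the enzyme prefers the antipode, the recovered alcohol is benzoylated with BzCl and pyridine instead.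

Step 5. The wrong ketal C–O bond may cleave, losing the C6 oxygen. Acid may aromatise the dienal by loss of water or benzoic acid. The benzoyl group may migrate to the C6 hydroxyl. The fallback sets out from 8 and returns at 12. Non-basic methylenation (Zn, CH2Br2, TiCl4, THF) gives the exocyclic alkene (1R,5R,8R)-3,3-dimethyl-9-methylidene-2,4-dioxabicyclo[3.3.1]non-6-en-8-yl benzoate F4. Mild ketal hydrolysis (80% aqueous AcOH, rt) gives the diol (1R,4R,6R)-4,6-dihydroxy-5-methylidenecyclohex-2-en-1-yl benzoate F5. Ph3SiOReO3-catalysed 1,3-transposition of the doubly allylic alcohol (Et2O, −40 °C), driven by formation of the conjugated diene, moves the C2 oxygen to the exocyclic carbon and gives 12.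

Further compounds
F1 | step 2 | rac-3,3-dimethyl-6-(pyrrolidin-1-yl)-2,4-dioxabicyclo[3.3.1]nonan-9-one (racemate, one enantiomer drawn, amine-bearing carbon as a mixture of epimers) | O=C1[C@H]2C(N3CCCC3)CC[C@@H]1OC(C)(C)O2
F2 | step 2 | rac-3,3-dimethyl-6-(1-oxidopyrrolidin-1-ium-1-yl)-2,4-dioxabicyclo[3.3.1]nonan-9-one (racemate, one enantiomer drawn) | O=C1[C@H]2C([N+]3([O-])CCCC3)CC[C@@H]1OC(C)(C)O2
F3 | step 3 | rac-(1S,5R,8R)-8-hydroxy-3,3-dimethyl-2,4-dioxabicyclo[3.3.1]non-6-en-9-one (racemate, one enantiomer drawn) | O=C1[C@H]2C=C[C@@H](O)[C@@H]1OC(C)(C)O2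
F4 | step 5 | (1R,5R,8R)-3,3-dimethyl-9-methylidene-2,4-dioxabicyclo[3.3.1]non-6-en-8-yl benzoate | C=C1[C@H]2C=C[C@@H](OC(=O)c3ccccc3)[C@@H]1OC(C)(C)O2
F5 | step 5 | (1R,4R,6R)-4,6-dihydroxy-5-methylidenecyclohex-2-en-1-yl benzoate | C=C1[C@H](O)C=C[C@@H](OC(=O)c2ccccc2)[C@@H]1O
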